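## Structural features

The target is an unsymmetrical furofuran lignan built on a cis-fused 3,7-dioxabicyclo[3.3.0]octane: ring A (C1, C2, O3, C4, C5) and ring B (C1, C5, C6, O7, C8) share the C1–C5 bond. Four contiguous stereocentres run C2–C1–C5–C6 (1S,2S,5S,6R); H1, H2 and H5 lie on the convex face, so the guaiacyl group on C2 is endo (inside the fold) and the 3-methoxy-4-prenyloxyphenyl group on C6 is exo. The two aryl groups differ only at the para oxygen (free phenol on the C2 ring, prenyl ether on the C6 ring), which rules out a dimerisation logic and calls for two phenol protecting groups that leave at different times. Fragile points are the benzylic C–O bonds C2–O3 and C6–O7, each activated by an electron-rich ring and so open to acid ionisation and hydrogenolysis, and the prenyl ether, which tolerates neither hydrogenation nor metal carbenoids nor strong Lewis acids. The endo aryl at C2 is the less stable arrangement, so any reversible ionisation at C2 leads toward the exo,exo isomer. The real difficulty is therefore to place an endo aryl at C2 beside an exo aryl at C6 in one enantiomer and then finish the skeleton without acid. The key step exploits that O3 of ring A can be the oxygen of a C2 aryl ketone, and that O3–C4 can be formed when this oxygen opens a cyclopropane C1–C4–C5 fused to a ring B lactone. The C1–C4 bond, absent from the target, is what first ties C5 to the exo aryl at C6, and its cleavage leaves a C1=C2 enol ether whose convex face then fixes C1 and C2.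

## Logic of the disconnections

21 ⇒ 20. The phenolic O–Si bond is cut. The free phenol of the C2 ring must stay masked while the other phenol is alkylated and while hydride and sulfonyl chloride are used. The gain is a precursor with no acidic group. The demand is a final fluoride step that touches neither the prenyl ether nor the benzylic ethers.

20 ⇒ 18. The O7–C8 bond of ring B is cut. An ether closed by displacement at the primary carbon C8 needs only base, so C2 and C6 cannot ionise. The bicycle simplifies to a monocyclic oxolane diol. The forward step must activate the primary hydroxyl selectively and let the C6 oxygen attack, with retention at C6.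

18 ⇒ 17. C8 is returned to the carboxyl level and the C8(=O)–O7 lactone is restored. The lactone is the form in which ring B leaves the key step. The demand is a hydride reduction that spares the aryl silyl ether and the prenyl alkene.

17 ⇒ 16. The aryl O–CH2 bond of the prenyl ether is cut. The alkene cannot pass the hydrogenation, so it is attached directly afterwards. The forward alkylation must hit one phenol while the other stays silylated, under a base too weak to touch C1–H.

16 ⇒ 15. The hydrogens at C1 and C2 are removed (C1=C2) and the benzyl group is put back on the C6-ring phenol. One syn addition of hydrogen sets both C1 and C2, and the benzyl ether falls in the same operation. Two stereocentres are removed. The demand is convex-face delivery without hydrogenolysis of C2–O3 or C6–O7.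

15 ⇒ 13 (key). The O3–C4 bond is cut and C1–C4 is reconnected. The enol ether oxygen becomes the oxygen of an aroyl ketone. Ring A is exchanged for a cyclopropane that can be built stereoselectively on ring B, and the two aryl groups now belong to separate building blocks. The forward step must open the cyclopropane at C4 and not at C5.

13 ⇒ 12. The C1–C4 and C1–C5 bonds are cut (carbene plus alkene). The intramolecular cyclopropanation closes the ring B lactone and the three-membered ring together, with C6 directing. Two rings and the stereocentres C1 and C5 disappear. The demand is addition anti to the aryl group and chemoselectivity over the arenes.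

12 ⇒ 11. The C1=N2 unit is removed. The diazo group is placed on an active methylene between ketone and ester. The demand is a mild base-mediated diazo transfer.

11 ⇒ 4 + 9 (through 10). The ester bond O7–C8 is cut. This is the only heteroatom link between the two aryl halves, so the route becomes convergent. The forward acylation must leave the C6–O bond of an ionisation-prone benzylic allylic alcohol intact.

9 ⇒ 7 + 8. The C1–C2 bond between the aroyl carbon and the malonyl carbon is cut. C1 and C8 come from a malonate equivalent that later releases the acylketene. The demand is a clean C-acylation.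

7 ⇒ 5. The O–Si bond is cut. The demand is selective hydrolysis of the silyl ester formed alongside the silyl ether.

4 ⇒ 3. No skeletal bond is cut; the C6 stereocentre is traced to the racemate. Kinetic resolution by asymmetric epoxidation is reliable for secondary allylic alcohols and can be driven to high enantiomeric purity. The demand is the tartrate enantiomer that consumes the unwanted alcohol; the cost is half of the material.

3 ⇒ 1 + 2. The C5–C6 bond is cut. The vinyl group supplies C4 and C5. Both partners are purchasable.

## Other disconnections considered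

Alternative 1: The cut is C4–C5 and C1–C2 of ring A, leading to the alkenyl methylene acetal A1, a 4-[(Z)-3-arylprop-1-enyl]-5-aryl-1,3-dioxolane.
- **Forward key step:** SnCl4 ionises the acetal to an oxocarbenium ion at C4. C5 of the Z-alkene attacks it, and the positive charge developing at C1 is quenched by a 1,2-shift of C2 from C8. This contracts the ring to the oxolane and releases C8 as the aldehyde of the all-cis product A2.
- **In its favour:** two C–C bonds and three contiguous stereocentres (C1, C2, C5) are formed in one step from a chair-like arrangement. The chosen key step makes one C–O bond and no stereocentre, so on bonds and stereocentres per step the alternative is the better.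
- **Against it here:** A2 contains neither ring B nor the C6 stereocentre. C6 is still a benzylic CH2, so aldehyde reduction and a benzylic oxidative cyclisation must follow on a ring that already carries the acid-sensitive C2–O3 bond. The alkene is 1,2-disubstituted, so the cation at C1 is only secondary and sits next to the oxygenated C8. The all-cis aldehyde A2 can epimerise at C1, and the sulfonate that tames the C2 aryl must be removed with strong base at the end.
- **Comparison:** both plans draw the absolute configuration from one carbinol centre, and are equal on that point. The chosen plan has all four stereocentres one step after its key step and works under neutral nucleophilic catalysis, whereas the alternative is cationic throughout. The step count is expected to be equal or higher for the alternative.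

Alternative 2: The cut is C5–C6 and C6–O7 of ring B, leading to the cis-dihydrofuran alcohol A3 and aldehyde 1.
- **Forward key step:** TMSOTf condenses the primary hydroxyl of A3 with 1 to an O7=C6 oxocarbenium ion. The enol ether carbon C5 attacks it and closes ring B, and Et3SiH reduces the resulting O3=C4 oxocarbenium ion to give A4.
- **In its favour:** it is the most convergent plan. Two bonds, one ring and two stereocentres (C5, C6) arise in one operation, and the lactone adjustment of steps 11 and 12 is not needed, so on convergence and redox economy the alternative is the better. The preference for an exo aryl at C6 rests on the same convex-face argument as in the chosen plan, an equal point.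
- **Against it here:** A3 is itself demanding, with two stereocentres and an acid-labile enol ether, and reaching it enantiopure should cost about as many steps as reaching 13. The key step runs under a strong Lewis acid in the presence of the benzylic C2–O3 bond, so loss of the endo configuration threatens; this is why the C2 aryl has to be deactivated as a sulfonate. Premature silane reduction of the first oxocarbenium ion can compete. Three steps still follow A4: debenzylation, prenylation and sulfonate cleavage.
- **Comparison:** the alternative is shorter after its key step but concentrates its risk in one acid-mediated cascade. The chosen plan spreads the risk over well-precedented single events and keeps acid away from the finished skeleton.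

Alternative 3: The cut is C1–C8 of ring B, leading to the alkoxyacetic acid A5, in which the O7–CH2–CO2H chain hangs on C6 and ring A is a 5-aryl-2,3-dihydrofuran.
- **Forward key step:** oxidative decarboxylation gives the O7–CH2 radical, which closes 5-exo-trig onto C1. The benzylic C2 radical then takes a hydrogen atom from a thiol to give A6, which is the same compound as 20.
- **In its favour:** the near-neutral radical conditions leave the prenyl ether and both benzylic ethers alone, so only desilylation follows; on endgame length the alternative is the better. The key step forms a C–C bond and sets C1 and C2. The convex-face argument for hydrogen delivery at C2 is the same as for the hydrogenation of 15, an equal point.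
- **Against it here:** a nucleophilic α-alkoxyalkyl radical adds to an electron-rich enol ether carbon, a polarity mismatch offset only by intramolecularity. The C2 radical is planar and stabilised, so the endo/exo outcome rests on one small hydrogen donor. Thiyl radicals can add to the prenyl alkene. A5 needs the C5/C6 relationship set in an open chain and combines a free acid with an acid-labile aryl enol ether.
- **Comparison:** the chosen plan fixes C5 against C6 on a ring by cyclopropanation, which is more secure than the open-chain control needed for A5, but it pays two extra steps for the lactone-to-ether change.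

Key step: step 8

Assumption: 4-benzyloxy-3-methoxybenzaldehyde 1 (the O-benzyl ether of vanillin) is bought as such, and the titanium tartrate resolution is taken to follow its usual sense for 1-arylallyl alcohols, so that D-(−)-DIPT consumes the S enantiomer.

## Route

Step 1
Reactants: 1 4-benzyloxy-3-methoxybenzaldehyde; 2 vinylmagnesium bromide
Product: 3 rac-1-(4-benzyloxy-3-methoxyphenyl)prop-2-en-1-ol
Conditions: THF, −78 → 0 °C; aq. NH4Cl
Reagents that add atoms: none
Why: Grignard 1,2-addition to a non-enolisable aryl aldehyde forms C5–C6; C6 arises as a racemate that is resolved in step 2.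

Step 2
Reactants: 3 rac-1-(4-benzyloxy-3-methoxyphenyl)prop-2-en-1-ol
Product: 4 (R)-1-(4-benzyloxy-3-methoxyphenyl)prop-2-en-1-ol
Conditions: Ti(OiPr)4, D-(−)-DIPT, t-BuOOH (0.6 equiv), 4 Å MS, CH2Cl2, −20 °C
Reagents that add atoms: none
Why: Sharpless kinetic resolution of a secondary allylic alcohol; with D-(−)-DIPT the S enantiomer should be epoxidised faster, so the R alcohol is recovered, and running slightly past half conversion should raise its enantiomeric purity. The absolute configuration of C6 is fixed here.

Step 3
Reactants: 5 vanillic acid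
Product: 7 3-methoxy-4-(triisopropylsilyloxy)benzoic acid, via triisopropylsilyl ester 6 (not isolated)
Conditions: TIPSCl (2.2 equiv), imidazole, DMF, rt; then AcOH–THF–H2O, rt
Reagents that add atoms: triisopropylsilyl chloride, CC(C)[Si](Cl)(C(C)C)C(C)C
Why: Imidazole-mediated silylation takes both the phenol and the acid; the silyl ester is far more labile than the aryl silyl ether and should hydrolyse selectively under the mild acidic work-up.

Step 4
Reactants: 7 3-methoxy-4-(triisopropylsilyloxy)benzoic acid; 8 Meldrum's acid
Product: 9 5-{hydroxy[3-methoxy-4-(triisopropylsilyloxy)phenyl]methylidene}-2,2-dimethyl-1,3-dioxane-4,6-dione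
Conditions: DCC, DMAP, CH2Cl2, 0 °C → rt
Reagents that add atoms: none
Why: Carbodiimide-mediated C-acylation of Meldrum's acid under DMAP catalysis should give the enolised acyl Meldrum's acid, a stored form of the aroylketene.

Step 5
Reactants: 9 5-{hydroxy[3-methoxy-4-(triisopropylsilyloxy)phenyl]methylidene}-2,2-dimethyl-1,3-dioxane-4,6-dione; 4 (R)-1-(4-benzyloxy-3-methoxyphenyl)prop-2-en-1-ol
Product: 11 (R)-1-(4-benzyloxy-3-methoxyphenyl)prop-2-enyl 3-[3-methoxy-4-(triisopropylsilyloxy)phenyl]-3-oxopropanoate, via aroylketene 10 (not isolated)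
Conditions: toluene, 80 °C
Reagents that add atoms: none
Why: Thermal fragmentation of the acyl Meldrum's acid (loss of acetone and CO2) gives the acylketene, which the secondary alcohol traps as the β-keto ester; the C6–O bond is not broken, so the configuration is retained.

Step 6
Reactants: 11 (R)-1-(4-benzyloxy-3-methoxyphenyl)prop-2-enyl 3-[3-methoxy-4-(triisopropylsilyloxy)phenyl]-3-oxopropanoate
Product: 12 (R)-1-(4-benzyloxy-3-methoxyphenyl)prop-2-enyl 2-diazo-3-[3-methoxy-4-(triisopropylsilyloxy)phenyl]-3-oxopropanoate
Conditions: p-ABSA, Et3N, MeCN, 0 °C → rt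
Reagents that add atoms: 4-acetamidobenzenesulfonyl azide (p-ABSA), CC(=O)Nc1ccc(S(=O)(=O)N=[N+]=[N-])cc1
Why: Regitz diazo transfer to the active methylene of a β-keto ester; the mild amine base should leave the aryl silyl ether and the allylic ester untouched.

Step 7
Reactants: 12 (R)-1-(4-benzyloxy-3-methoxyphenyl)prop-2-enyl 2-diazo-3-[3-methoxy-4-(triisopropylsilyloxy)phenyl]-3-oxopropanoate
Product: 13 (1S,4R,5R)-4-(4-benzyloxy-3-methoxyphenyl)-1-[3-methoxy-4-(triisopropylsilyloxy)benzoyl]-3-oxabicyclo[3.1.0]hexan-2-one
Conditions: Rh2(OAc)4 (1 mol %), CH2Cl2, reflux, slow addition of 12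
Reagents that add atoms: none
Why: Intramolecular cyclopropanation of the vinyl group by the rhodium carbenoid forms C1–C4 and C1–C5 and closes the ring B lactone. The cis ring fusion is enforced by the tether, and the aryl group at C6 should take the exo position anti to the new cyclopropane, so C5 is set relative to C6 (the carbinol hydrogen, not the aryl group, eclipses the alkene, minimising allylic 1,3-strain).

Step 8
Reactants: 13 (1S,4R,5R)-4-(4-benzyloxy-3-methoxyphenyl)-1-[3-methoxy-4-(triisopropylsilyloxy)benzoyl]-3-oxabicyclo[3.1.0]hexan-2-one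
Product: 15 (5S,6R)-6-(4-benzyloxy-3-methoxyphenyl)-2-[3-methoxy-4-(triisopropylsilyloxy)phenyl]-3,7-dioxabicyclo[3.3.0]oct-1-en-8-one, via iodomethyl enolate 14 (not isolated)
Conditions: NaI (0.5 equiv), DMF, 80–90 °C
Reagents that add atoms: none
Why: Cloke–Wilson rearrangement of a doubly activated acylcyclopropane under nucleophilic catalysis; the closest known reaction type is the iodide- or amine-catalysed ring expansion of 1-acylcyclopropane-1-carboxylates to 4,5-dihydrofuran-3-carboxylates. Iodide attacks the cyclopropane methylene C4 in an SN2 homoconjugate addition, breaks C1–C4, releases the strain of the bicyclo[3.1.0] system and gives the β-keto lactone enolate 14. The ketone enolate oxygen then displaces iodide at C4 in a 5-exo-tet closure that forms O3–C4 and ring A. The competing 3-exo-tet C-alkylation only returns 13 and attack by the lactone oxygen would give a less stable ketene acetal, so the sequence should funnel to the conjugated vinylogous carbonate 15. No stereocentre is created: C5 and C6 keep all their bonds and C1 becomes sp2. The selectivity needed is regiochemical, cleavage of C1–C4 and not of C1–C5, and it is secured because C4 is the only unhindered primary carbon while C5 is a ring-fusion methine. The second requirement, that iodide does not dealkylate the benzylic lactone at C6, is met by a sub-stoichiometric amount of iodide at moderate temperature and by the absence of Lewis acids that would ionise C6–O7.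

Step 9
Reactants: 15 (5S,6R)-6-(4-benzyloxy-3-methoxyphenyl)-2-[3-methoxy-4-(triisopropylsilyloxy)phenyl]-3,7-dioxabicyclo[3.3.0]oct-1-en-8-one
Product: 16 (1R,2S,5S,6R)-6-(4-hydroxy-3-methoxyphenyl)-2-[3-methoxy-4-(triisopropylsilyloxy)phenyl]-3,7-dioxabicyclo[3.3.0]octan-8-one
Conditions: H2 (1–3 atm), 10% Pd/C, EtOAc, rt
Reagents that add atoms: none
Why: Heterogeneous catalytic hydrogenation adds H2 syn to C1=C2 from the convex face (the side of H5, away from the fold of ring B), so H1 and H2 become cis to H5 and the C2 aryl group becomes endo. The benzyl aryl ether is hydrogenolysed in the same operation; neutral solvent and low pressure should spare C2–O3 and C6–O7.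

Step 10
Reactants: 16 (1R,2S,5S,6R)-6-(4-hydroxy-3-methoxyphenyl)-2-[3-methoxy-4-(triisopropylsilyloxy)phenyl]-3,7-dioxabicyclo[3.3.0]octan-8-one
Product: 17 (1R,2S,5S,6R)-2-[3-methoxy-4-(triisopropylsilyloxy)phenyl]-6-[3-methoxy-4-(3-methylbut-2-enyloxy)phenyl]-3,7-dioxabicyclo[3.3.0]octan-8-one
Conditions: prenyl bromide, K2CO3, acetone, rt → 40 °C
Reagents that add atoms: prenyl bromide (1-bromo-3-methylbut-2-ene), CC(C)=CCBr
Why: Williamson etherification of the only free phenol; carbonate in acetone should be too weak to deprotonate C1–H or to cleave the aryl silyl ether.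

Step 11
Reactants: 17 (1R,2S,5S,6R)-2-[3-methoxy-4-(triisopropylsilyloxy)phenyl]-6-[3-methoxy-4-(3-methylbut-2-enyloxy)phenyl]-3,7-dioxabicyclo[3.3.0]octan-8-one
Product: 18 [(2S,3S,4S)-4-{(R)-hydroxy[3-methoxy-4-(3-methylbut-2-enyloxy)phenyl]methyl}-2-[3-methoxy-4-(triisopropylsilyloxy)phenyl]oxolan-3-yl]methanol
Conditions: LiAlH4, THF, 0 °C
Reagents that add atoms: none
Why: Hydride reduction of the lactone to the 1,4-diol; no stereocentre is touched, and the prenyl ether, the benzylic ether C2–O3 and the aryl silyl ether should be inert at 0 °C.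

Step 12
Reactants: 18 [(2S,3S,4S)-4-{(R)-hydroxy[3-methoxy-4-(3-methylbut-2-enyloxy)phenyl]methyl}-2-[3-methoxy-4-(triisopropylsilyloxy)phenyl]oxolan-3-yl]methanol
Product: 20 (1S,2S,5S,6R)-2-[3-methoxy-4-(triisopropylsilyloxy)phenyl]-6-[3-methoxy-4-(3-methylbut-2-enyloxy)phenyl]-3,7-dioxabicyclo[3.3.0]octane, via primary mesylate 19 (not isolated)
Conditions: MsCl (1.1 equiv), Et3N, CH2Cl2, −20 °C → rt
Reagents that add atoms: none
Why: Selective sulfonylation of the less hindered primary hydroxyl at C8, followed by intramolecular Williamson etherification (5-exo-tet) by the C6 oxygen, closes ring B with retention at C6. The medium stays basic, so the endo aryl at C2 should not epimerise.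

Step 13
Reactants: 20 (1S,2S,5S,6R)-2-[3-methoxy-4-(triisopropylsilyloxy)phenyl]-6-[3-methoxy-4-(3-methylbut-2-enyloxy)phenyl]-3,7-dioxabicyclo[3.3.0]octane
Product: 21 2-methoxy-4-{(1S,2S,5S,6R)-6-[3-methoxy-4-(3-methylbut-2-enyloxy)phenyl]-3,7-dioxabicyclo[3.3.0]octan-2-yl}phenol
Conditions: TBAF, AcOH, THF, 0 °C → rt
Reagents that add atoms: none
Why: Fluoride-mediated cleavage of the aryl silyl ether; buffering with acetic acid keeps the medium near neutral, so neither the prenyl ether nor the benzylic ethers should be affected.

## Compound list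

1 | 4-benzyloxy-3-methoxybenzaldehyde (O-benzylvanillin) | COc1cc(C=O)ccc1OCc1ccccc1 | starting material
2 | vinylmagnesium bromide | C=C[Mg]Br | starting material
3 | rac-1-(4-benzyloxy-3-methoxyphenyl)prop-2-en-1-ol | C=CC(O)c1ccc(OCc2ccccc2)c(OC)c1 | intermediate
4 | (R)-1-(4-benzyloxy-3-methoxyphenyl)prop-2-en-1-ol | C=C[C@@H](O)c1ccc(OCc2ccccc2)c(OC)c1 | intermediate
5 | vanillic acid | COc1cc(C(=O)O)ccc1O | starting material
6 | triisopropylsilyl 3-methoxy-4-(triisopropylsilyloxy)benzoate (not isolated) | COc1cc(C(=O)O[Si](C(C)C)(C(C)C)C(C)C)ccc1O[Si](C(C)C)(C(C)C)C(C)C | intermediate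
7 | 3-methoxy-4-(triisopropylsilyloxy)benzoic acid | COc1cc(C(=O)O)ccc1O[Si](C(C)C)(C(C)C)C(C)C | intermediate
8 | Meldrum's acid | CC1(C)OC(=O)CC(=O)O1 | starting material
9 | 5-{hydroxy[3-methoxy-4-(triisopropylsilyloxy)phenyl]methylidene}-2,2-dimethyl-1,3-dioxane-4,6-dione | CC1(C)OC(=O)C(=C(O)c2ccc(O[Si](C(C)C)(C(C)C)C(C)C)c(OC)c2)C(=O)O1 | intermediate
10 | [3-methoxy-4-(triisopropylsilyloxy)benzoyl]ketene (not isolated) | O=C=CC(=O)c1ccc(O[Si](C(C)C)(C(C)C)C(C)C)c(OC)c1 | intermediate
11 | (R)-1-(4-benzyloxy-3-methoxyphenyl)prop-2-enyl 3-[3-methoxy-4-(triisopropylsilyloxy)phenyl]-3-oxopropanoate | C=C[C@@H](OC(=O)CC(=O)c1ccc(O[Si](C(C)C)(C(C)C)C(C)C)c(OC)c1)c1ccc(OCc2ccccc2)c(OC)c1 | intermediate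
12 | (R)-1-(4-benzyloxy-3-methoxyphenyl)prop-2-enyl 2-diazo-3-[3-methoxy-4-(triisopropylsilyloxy)phenyl]-3-oxopropanoate | C=C[C@@H](OC(=O)C(=[N+]=[N-])C(=O)c1ccc(O[Si](C(C)C)(C(C)C)C(C)C)c(OC)c1)c1ccc(OCc2ccccc2)c(OC)c1 | intermediate
13 | (1S,4R,5R)-4-(4-benzyloxy-3-methoxyphenyl)-1-[3-methoxy-4-(triisopropylsilyloxy)benzoyl]-3-oxabicyclo[3.1.0]hexan-2-one | O=C(c1ccc(O[Si](C(C)C)(C(C)C)C(C)C)c(OC)c1)[C@]12C[C@H]1[C@H](c1ccc(OCc3ccccc3)c(OC)c1)OC2=O | intermediate
14 | sodium enolate of (4R,5R)-5-(4-benzyloxy-3-methoxyphenyl)-4-(iodomethyl)-3-[3-methoxy-4-(triisopropylsilyloxy)benzoyl]oxolan-2-one (not isolated) | O=C1O[C@@H](c2ccc(OCc3ccccc3)c(OC)c2)[C@H](CI)C1=C([O-])c1ccc(O[Si](C(C)C)(C(C)C)C(C)C)c(OC)c1.[Na+] | intermediate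
15 | (5S,6R)-6-(4-benzyloxy-3-methoxyphenyl)-2-[3-methoxy-4-(triisopropylsilyloxy)phenyl]-3,7-dioxabicyclo[3.3.0]oct-1-en-8-one | O=C1O[C@@H](c2ccc(OCc3ccccc3)c(OC)c2)[C@@H]2COC(c3ccc(O[Si](C(C)C)(C(C)C)C(C)C)c(OC)c3)=C12 | intermediate
16 | (1R,2S,5S,6R)-6-(4-hydroxy-3-methoxyphenyl)-2-[3-methoxy-4-(triisopropylsilyloxy)phenyl]-3,7-dioxabicyclo[3.3.0]octan-8-one | COc1cc([C@H]2OC[C@@H]3[C@H]2C(=O)O[C@H]3c2ccc(O)c(OC)c2)ccc1O[Si](C(C)C)(C(C)C)C(C)C | intermediate
17 | (1R,2S,5S,6R)-2-[3-methoxy-4-(triisopropylsilyloxy)phenyl]-6-[3-methoxy-4-(3-methylbut-2-enyloxy)phenyl]-3,7-dioxabicyclo[3.3.0]octan-8-one | COc1cc([C@H]2OC[C@@H]3[C@H]2C(=O)O[C@H]3c2ccc(OCC=C(C)C)c(OC)c2)ccc1O[Si](C(C)C)(C(C)C)C(C)C | intermediate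
18 | [(2S,3S,4S)-4-{(R)-hydroxy[3-methoxy-4-(3-methylbut-2-enyloxy)phenyl]methyl}-2-[3-methoxy-4-(triisopropylsilyloxy)phenyl]oxolan-3-yl]methanol | COc1cc([C@H]2OC[C@@H]([C@@H](O)c3ccc(OCC=C(C)C)c(OC)c3)[C@H]2CO)ccc1O[Si](C(C)C)(C(C)C)C(C)C | intermediate
19 | primary (C8) methanesulfonate of 18 (not isolated) | COc1cc([C@H]2OC[C@@H]([C@@H](O)c3ccc(OCC=C(C)C)c(OC)c3)[C@H]2COS(C)(=O)=O)ccc1O[Si](C(C)C)(C(C)C)C(C)C | intermediate
20 | (1S,2S,5S,6R)-2-[3-methoxy-4-(triisopropylsilyloxy)phenyl]-6-[3-methoxy-4-(3-methylbut-2-enyloxy)phenyl]-3,7-dioxabicyclo[3.3.0]octane | COc1cc([C@H]2OC[C@@H]3[C@H]2CO[C@H]3c2ccc(OCC=C(C)C)c(OC)c2)ccc1O[Si](C(C)C)(C(C)C)C(C)C | intermediate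
21 | 2-methoxy-4-{(1S,2S,5S,6R)-6-[3-methoxy-4-(3-methylbut-2-enyloxy)phenyl]-3,7-dioxabicyclo[3.3.0]octan-2-yl}phenol | COc1cc([C@H]2OC[C@@H]3[C@H]2CO[C@H]3c2ccc(OCC=C(C)C)c(OC)c2)ccc1O | target

## Step count and least certain steps

Total: 13 steps. Longest linear sequence: 11 steps (steps 1, 2 and 5–13 from 1; the branch from 5 through steps 3 and 4 joins at step 5 and is equally long).

Risk at step 8 (key step): the ring expansion may stall at the ring-opened stage, or iodide may dealkylate the benzylic lactone carbon C6 with subsequent decarboxylation. Both electrophilic carbons are available to iodide, and the electron-rich aroyl group makes the cyclopropane a weaker acceptor. Fallback, from 13 back to 15: the bond formation is split into two polar events. MgI2 in THF at room temperature opens the chelated 1,3-dicarbonyl cyclopropane stoichiometrically, and aqueous quench should give (4R,5R)-5-(4-benzyloxy-3-methoxyphenyl)-4-(iodomethyl)-3-[3-methoxy-4-(triisopropylsilyloxy)benzoyl]oxolan-2-one F1. AgOTf with 2,6-lutidine in CH2Cl2 then pulls iodide from C4 while the keto-enol oxygen closes ring A (silver-assisted O-alkylation of an ambident 1,3-dicarbonyl), which rejoins the route at 15.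

Risk at step 9: saturation of the tetrasubstituted push-pull alkene may be slow, so that hydrogenolysis of C6–O7 or C2–O3 competes, or face selectivity may be incomplete. Fallback, from 15 back to 16: ionic hydrogenation with Et3SiH and CF3CO2H in CH2Cl2 at −20 °C. Protonation at C1 on the convex face gives the aryl-stabilised C2 oxocarbenium ion, and hydride is delivered to C2 from the same face. This should give (1R,2S,5S,6R)-6-(4-benzyloxy-3-methoxyphenyl)-2-[3-methoxy-4-(triisopropylsilyloxy)phenyl]-3,7-dioxabicyclo[3.3.0]octan-8-one F2. A brief hydrogenolysis of its benzyl ether over Pd/C in EtOAc then gives 16; the exposure to palladium is short because the alkene is already reduced.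

Risk at step 7: exo/endo selectivity relative to the C6 aryl group may be poor, or the carbenoid may be diverted into the electron-rich arenes or the benzylic CH2 of the benzyl ether. Fallback, from 11 directly to 13 (bypassing 12): oxidative radical cyclisation with Mn(OAc)3·2H2O and Cu(OAc)2 in AcOH. The radical of the β-keto ester closes 5-exo onto the vinyl group with the aryl group pseudo-equatorial, and the adduct is oxidised to the cyclopropane. This is a known way to 1-acyl-3-oxabicyclo[3.1.0]hexan-2-ones and makes no new compound (entry F0).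

Risk at step 5: the electron-rich benzylic allylic alcohol or its ester may ionise in the hot solution of the acidic acyl Meldrum's acid, causing racemisation at C6 or 1,3-transposition to the cinnamyl isomer. Fallback, from 4 and 7 back to 11, all under basic conditions: 4 is acetylated (Ac2O, Et3N, DMAP, CH2Cl2, 0 °C) to (R)-1-(4-benzyloxy-3-methoxyphenyl)prop-2-enyl acetate F3. Acid 7 is converted with carbonyldiimidazole into 1-[3-methoxy-4-(triisopropylsilyloxy)benzoyl]imidazole F4. The lithium enolate of F3 (LiN(SiMe3)2, 2.2 equiv, THF, −78 °C) is then acylated by F4 in a crossed Claisen condensation to give 11.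

Risk at step 12: sulfonylation may occur at the benzylic C6 hydroxyl instead of C8, followed by ionisation at C6 or elimination. Fallback, from 17 back to 20: the lactone is reduced with i-Bu2AlH (CH2Cl2, −78 °C) to the lactol (1R,2S,5S,6R)-2-[3-methoxy-4-(triisopropylsilyloxy)phenyl]-6-[3-methoxy-4-(3-methylbut-2-enyloxy)phenyl]-3,7-dioxabicyclo[3.3.0]octan-8-ol F5. The C8 oxocarbenium ion is then reduced with Et3SiH and BF3·OEt2 at −78 °C to give 20. The acid exposure must be short and cold because of the prenyl ether and the benzylic ethers.

## Further compounds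

F1 | step 8 | (4R,5R)-5-(4-benzyloxy-3-methoxyphenyl)-4-(iodomethyl)-3-[3-methoxy-4-(triisopropylsilyloxy)benzoyl]oxolan-2-one (C3 epimers and enol) | O=C1O[C@@H](c2ccc(OCc3ccccc3)c(OC)c2)[C@H](CI)C1C(=O)c1ccc(O[Si](C(C)C)(C(C)C)C(C)C)c(OC)c1
F2 | step 9 | (1R,2S,5S,6R)-6-(4-benzyloxy-3-methoxyphenyl)-2-[3-methoxy-4-(triisopropylsilyloxy)phenyl]-3,7-dioxabicyclo[3.3.0]octan-8-one | COc1cc([C@H]2OC[C@@H]3[C@H]2C(=O)O[C@H]3c2ccc(OCc3ccccc3)c(OC)c2)ccc1O[Si](C(C)C)(C(C)C)C(C)C
F0 | step 7 | none | none
F3 | step 5 | (R)-1-(4-benzyloxy-3-methoxyphenyl)prop-2-enyl acetate | C=C[C@@H](OC(C)=O)c1ccc(OCc2ccccc2)c(OC)c1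
F4 | step 5 | 1-[3-methoxy-4-(triisopropylsilyloxy)benzoyl]imidazole | O=C(c1ccc(O[Si](C(C)C)(C(C)C)C(C)C)c(OC)c1)n1ccnc1
F5 | step 12 | (1R,2S,5S,6R)-2-[3-methoxy-4-(triisopropylsilyloxy)phenyl]-6-[3-methoxy-4-(3-methylbut-2-enyloxy)phenyl]-3,7-dioxabicyclo[3.3.0]octan-8-ol (both C8 anomers) | COc1cc([C@H]2OC[C@@H]3[C@H]2C(O)O[C@H]3c2ccc(OCC=C(C)C)c(OC)c2)ccc1O[Si](C(C)C)(C(C)C)C(C)C
A1 | alternative 1 | (4R,5R)-4-[(Z)-3-(4-benzyloxy-3-methoxyphenyl)prop-1-enyl]-5-(3-methoxy-4-methylsulfonyloxyphenyl)-1,3-dioxolane | COc1cc([C@H]2OCO[C@@H]2/C=C\Cc2ccc(OCc3ccccc3)c(OC)c2)ccc1OS(C)(=O)=O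
A2 | alternative 1 | (2S,3R,4S)-4-(4-benzyloxy-3-methoxybenzyl)-2-(3-methoxy-4-methylsulfonyloxyphenyl)oxolane-3-carbaldehyde | COc1cc([C@H]2OC[C@@H](Cc3ccc(OCc4ccccc4)c(OC)c3)[C@H]2C=O)ccc1OS(C)(=O)=O
A3 | alternative 2 | [(2S,3S)-2-(3-methoxy-4-methylsulfonyloxyphenyl)-2,3-dihydrofuran-3-yl]methanol | COc1cc([C@H]2OC=C[C@H]2CO)ccc1OS(C)(=O)=O
A4 | alternative 2 | (1S,2S,5S,6R)-6-(4-benzyloxy-3-methoxyphenyl)-2-(3-methoxy-4-methylsulfonyloxyphenyl)-3,7-dioxabicyclo[3.3.0]octane | COc1cc([C@H]2OC[C@@H]3[C@H]2CO[C@H]3c2ccc(OCc3ccccc3)c(OC)c2)ccc1OS(C)(=O)=O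
A5 | alternative 3 | 2-{(R)-[3-methoxy-4-(3-methylbut-2-enyloxy)phenyl]{(3S)-5-[3-methoxy-4-(triisopropylsilyloxy)phenyl]-2,3-dihydrofuran-3-yl}methoxy}acetic acid | OC(=O)CO[C@H]([C@@H]1COC(c2ccc(O[Si](C(C)C)(C(C)C)C(C)C)c(OC)c2)=C1)c1ccc(OCC=C(C)C)c(OC)c1
A6 | alternative 3 | (1S,2S,5S,6R)-2-[3-methoxy-4-(triisopropylsilyloxy)phenyl]-6-[3-methoxy-4-(3-methylbut-2-enyloxy)phenyl]-3,7-dioxabicyclo[3.3.0]octane (identical with 20) | COc1cc([C@H]2OC[C@@H]3[C@H]2CO[C@H]3c2ccc(OCC=C(C)C)c(OC)c2)ccc1O[Si](C(C)C)(C(C)C)C(C)C
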